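The target is a C2-symmetric trans-3,4-disubstituted oxolane. Lignan numbering is used: C7 benzylic, C8 next to it, C9 the C1 unit on C8, primes for the second half. The strategy rests on the chain C7–C8–C8'–C7', which is oxolane C3–C4 plus the two exocyclic ArCH(OH) carbons. Its (7S,8R,8'R,7'S) array and both benzylic C7–O bonds are those of an exo,exo-4,8-diaryl-3,7-dioxabicyclo[3.3.0]octane-2,6-dione (cis-fused bis-γ-lactone).
Disconnections: the oxolane ether C9–O–C9' comes from a 9,9'-diol with O7/O7' silylated. That diol comes from a tetraol, made by hydride cleavage of the two lactone acyl C–O bonds. The dilactone comes from making C8–C8' and both C7–O bonds at once, by oxidative β–β (8–8') homodimerisation of a ferulic amide of (2S,5S)-2,5-dimethylpyrrolidine.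
A bromine at aryl C5 (from 5-bromovanillin) closes the β–5 channel. It leaves in the final hydrogenolysis together with the phenol benzyl groups.
Ring order: both lactone rings form together (step 5), both are opened (step 7), and the oxolane closes last (step 10).

Key step: step 5

Assumption: both antipodes of trans-2,5-dimethylpyrrolidine are taken as purchasable, and the (2S,5S) antipode is chosen from the s-cis/anti-methyl model given in step 5; the sense of induction is to be checked on 11 by anomalous-dispersion X-ray analysis (two Br atoms), and the (2R,5R) amine would replace 5 without other change if the sense proved opposite.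

Step 1
Reactants: 1 5-bromovanillin (3-bromo-4-hydroxy-5-methoxybenzaldehyde); 2 malonic acid
Product: 3 (E)-5-bromoferulic acid [(E)-3-(3-bromo-4-hydroxy-5-methoxyphenyl)prop-2-enoic acid]
Conditions: pyridine, piperidine (cat.), 80 °C; then aq. HCl
Reagents that add atoms: none
Why: Knoevenagel–Doebner condensation, in which the decarboxylative elimination in warm pyridine should give only the (E)-cinnamic acid while the free phenol and the aryl bromide stay inert.

Step 2
Reactants: 3 (E)-5-bromoferulic acid
Product: 4 (E)-4-O-acetyl-5-bromoferulic acid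
Conditions: Ac2O, pyridine, rt; then H2O
Reagents that add atoms: acetic anhydride, CC(=O)OC(C)=O
Why: O-acetylation masks the only other acylable group before the acid is activated, and any mixed anhydride formed at the carboxyl group is hydrolysed in the aqueous work-up.

Step 3
Reactants: 4 (E)-4-O-acetyl-5-bromoferulic acid; 5 (2S,5S)-2,5-dimethylpyrrolidine
Product: 7 (E)-3-(4-acetoxy-3-bromo-5-methoxyphenyl)-1-[(2S,5S)-2,5-dimethylpyrrolidin-1-yl]prop-2-en-1-one, via acid chloride 6 (not isolated)
Conditions: (COCl)2, DMF (cat.), CH2Cl2, 0 °C → rt, concentrate; then 5, Et3N, CH2Cl2, 0 °C → rt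
Reagents that add atoms: oxalyl chloride, O=C(Cl)C(=O)Cl (gives the Cl of 6; none of its atoms remains in 7)
Why: Acid chloride formation followed by N-acylation is the most dependable way to acylate an α,α'-branched secondary amine, and neither the alkene geometry nor the stereocentres of 5 are touched.

Step 4
Reactants: 7 acetylated amide
Product: 8 (E)-3-(3-bromo-4-hydroxy-5-methoxyphenyl)-1-[(2S,5S)-2,5-dimethylpyrrolidin-1-yl]prop-2-en-1-one
Conditions: pyrrolidine (3 equiv), THF, rt
Reagents that add atoms: none
Why: Aminolysis of the activated aryl acetate by an unhindered amine is fast at room temperature, whereas the tertiary cinnamamide is neither cleaved nor a good Michael acceptor.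

Step 5
Reactants: 8 5-bromoferulic amide (two molecules)
Product: 11 (1S,4S,5S,8S)-4,8-bis(3-bromo-4-hydroxy-5-methoxyphenyl)-3,7-dioxabicyclo[3.3.0]octane-2,6-dione (exo,exo), via bis(quinone methide) 9 (not isolated), via bis(iminium ether) 10 (not isolated)
Conditions: Ag2O (0.6 equiv), 4 Å MS, CH2Cl2, dark, −10 °C; filter; then THF/aq. citric acid (pH 3), 0 °C → rt
Reagents that add atoms: water, O (supplies both lactone carbonyl oxygens; the former amide oxygens become the ring oxygens on C7 and C7')
Why: Proposed new method: Ag2O takes one electron and one proton from each phenol of 8, the two phenoxyl radicals, whose spin reaches C8 (the carbon α to the amide carbonyl), join C8 to C8' to give bis(quinone methide) 9, each amide oxygen then adds to the exocyclic quinone methide carbon C7 of the other half to give bis(iminium ether) 10, and acidic water converts both C=N+ groups into lactone carbonyls and releases the protonated auxiliary. The closest known reaction types are the FeCl3/O2 or laccase dimerisation of ferulic and sinapic acid to the racemic dilactones, the auxiliary-directed β–5 dimerisation of N-feruloyl imides with Ag2O, and the halolactonisation of tertiary amides through iminium ethers that are hydrolysed to lactones; untested is the use of an amide as the internal trap together with absolute control of a β–β coupling. Each of the two rings (O–C9'–C8'–C8–C7 and O–C9–C8–C8'–C7') closes in the 5-exo-trig mode, because the attacked C7=C1(aryl) bond lies outside the ring being made, and the resulting bicyclo[3.3.0] frame can only be cis-fused. C8 and C8' are set by the auxiliary: the tertiary amide keeps C7 syn to the carbonyl oxygen (s-cis, avoiding A(1,3) strain with the pyrrolidine), the methyl group on the pyrrolidine carbon that lies syn to C8 covers the Re face in the (2S,5S) series, so both radicals bond through their Si faces to give the like (8R,8'R) pair, while any mixed-face (unlike) pair cannot close to the bicycle and is removed as a different compound. C7 and C7' are set by the substrate, since each aryl group takes the convex exo side, cis to the adjacent bridgehead hydrogen, and the oxygen addition stays reversible until the phenolate is protonated, so the more stable exo,exo isomer should collect. The step needs β–β in place of β–5 and β–O–4 coupling, and this is secured by the bromine at C5, which occupies the only free position ortho to the phenol as the second methoxy group does in sinapic acid and, together with OMe, hinders the phenoxyl oxygen.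

Step 6
Reactants: 11 dibromodilactone
Product: 12 (1S,4S,5S,8S)-4,8-bis[4-(benzyloxy)-3-bromo-5-methoxyphenyl]-3,7-dioxabicyclo[3.3.0]octane-2,6-dione
Conditions: BnOH, PPh3, DIAD, THF, 0 °C → rt
Reagents that add atoms: benzyl alcohol, OCc1ccccc1
Why: Mitsunobu etherification alkylates the acidic o-bromophenols under essentially neutral conditions and so avoids the long-lived phenoxide of a carbonate/BnBr protocol, which could expel the benzylic carboxylate and open the lactones through a quinone methide; no stereocentre takes part.

Step 7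
Reactants: 12 bis(benzyl ether) dilactone
Product: 13 (1S,2R,3R,4S)-1,4-bis[4-(benzyloxy)-3-bromo-5-methoxyphenyl]-2,3-bis(hydroxymethyl)butane-1,4-diol
Conditions: LiAlH4, THF, 0 °C; Na2SO4·10H2O quench
Reagents that add atoms: none
Why: Hydride reduction of lactones to diols attacks only the carbonyl carbons, so the acyl C–O bonds break while both benzylic C7–O bonds and all four stereocentres are kept (C8/C8' change from S to R only because CH2OH ranks below C7), and aryl bromides and benzyl ethers survive at 0 °C.

Step 8
Reactants: 13 tetraol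
Product: 14 tetrakis(tert-butyldimethylsilyl) ether of 13
Conditions: TBSOTf (6 equiv), 2,6-lutidine, CH2Cl2, −78 → 0 °C
Reagents that add atoms: tert-butyldimethylsilyl triflate, CC(C)(C)[Si](C)(C)OS(=O)(=O)C(F)(F)F
Why: Exhaustive O-silylation with a silyl triflate and a hindered base covers even the crowded benzylic hydroxyls, takes place at oxygen only and, being cold and buffered, should not ionise C7–O.

Step 9
Reactants: 14 tetrasilyl ether
Product: 15 (2R,3R)-2,3-bis{(S)-[4-(benzyloxy)-3-bromo-5-methoxyphenyl](tert-butyldimethylsilyloxy)methyl}butane-1,4-diol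
Conditions: HF·pyridine, pyridine, THF, 0 °C (polypropylene vessel)
Reagents that add atoms: none
Why: Kinetically selective fluoride desilylation, in which the two primary silyl ethers are far more accessible than the secondary benzylic ones flanked by an aryl group and a branched carbon, and the excess pyridine keeps the medium too weakly acidic to ionise C7–O.

Step 10
Reactants: 15 9,9'-diol
Product: 17 (3R,4R)-3,4-bis{(S)-[4-(benzyloxy)-3-bromo-5-methoxyphenyl](tert-butyldimethylsilyloxy)methyl}oxolane, via monotosylate 16 (not isolated)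
Conditions: TsCl (1.1 equiv), DMAP (cat.), pyridine, 0 → 50 °C
Reagents that add atoms: p-toluenesulfonyl chloride, Cc1ccc(cc1)S(=O)(=O)Cl (gives the tosyl group of 16; none of its atoms remains in 17)
Why: Sulfonylation of one primary hydroxyl is followed by intramolecular Williamson-type 5-exo-tet displacement by the other, only the non-stereogenic C9/C9' react so that the trans-3,4 relation follows from 8R,8'R, the silylated O7/O7' cannot close the competing 7-O-9' ring, and the weak base avoids O-to-O silyl migration.

Step 11
Reactants: 17 bis(silyl ether) oxolane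
Product: 18 (3R,4R)-3,4-bis{(S)-[4-(benzyloxy)-3-bromo-5-methoxyphenyl](hydroxy)methyl}oxolane
Conditions: TBAF/AcOH (equimolar), THF, rt → 40 °C
Reagents that add atoms: none
Why: Fluoride cleaves the Si–O bonds at silicon, so both C7–O bonds and their configuration are retained, and the acetic acid buffer keeps the medium neutral.

Step 12
Reactants: 18 dibromo bis(benzyl ether) diol
Product: 19 (3R,4R)-3,4-bis[(S)-hydroxy(4-hydroxy-3-methoxyphenyl)methyl]oxolane (target)
Conditions: H2 (1 atm), Pd/C, NaOAc, EtOAc/EtOH, rt
Reagents that add atoms: none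
Why: Heterogeneous hydrogenolysis removes the two aryl benzyl ethers and the two aryl C–Br bonds in one operation (hydrodebromination of 5-bromo-blocked β–β dimers is a known reaction type), and NaOAc takes up the HBr so that the secondary benzylic alcohols are neither ionised nor reduced.

Compound list
1 | 5-bromovanillin | COc1cc(C=O)cc(Br)c1O | starting material
2 | malonic acid | OC(=O)CC(=O)O | starting material
3 | (E)-5-bromoferulic acid | COc1cc(/C=C/C(=O)O)cc(Br)c1O | intermediate
4 | (E)-4-O-acetyl-5-bromoferulic acid | COc1cc(/C=C/C(=O)O)cc(Br)c1OC(C)=O | intermediate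
5 | (2S,5S)-2,5-dimethylpyrrolidine | N1[C@@H](C)CC[C@@H]1C | starting material
6 | (E)-4-O-acetyl-5-bromoferuloyl chloride (not isolated) | COc1cc(/C=C/C(=O)Cl)cc(Br)c1OC(C)=O | intermediate
7 | (E)-N-(4-O-acetyl-5-bromoferuloyl)-(2S,5S)-2,5-dimethylpyrrolidine | COc1cc(/C=C/C(=O)N2[C@@H](C)CC[C@@H]2C)cc(Br)c1OC(C)=O | intermediate
8 | (E)-N-(5-bromoferuloyl)-(2S,5S)-2,5-dimethylpyrrolidine | COc1cc(/C=C/C(=O)N2[C@@H](C)CC[C@@H]2C)cc(Br)c1O | intermediate
9 | 8–8'-linked bis(quinone methide) diamide, like configuration at C8/C8' (not isolated) | COC1=CC(=C[C@@H](C(=O)N2[C@@H](C)CC[C@@H]2C)[C@@H](C=C2C=C(OC)C(=O)C(Br)=C2)C(=O)N2[C@@H](C)CC[C@@H]2C)C=C(Br)C1=O | intermediate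
10 | bicyclic bis(iminium ether), bis(phenolate) zwitterion (not isolated) | COc1cc([C@H]2OC(=[N+]4[C@@H](C)CC[C@@H]4C)[C@H]3[C@@H]2C(=[N+]2[C@@H](C)CC[C@@H]2C)O[C@@H]3c2cc(Br)c([O-])c(OC)c2)cc(Br)c1[O-] | intermediate
11 | (1S,4S,5S,8S)-4,8-bis(3-bromo-4-hydroxy-5-methoxyphenyl)-3,7-dioxabicyclo[3.3.0]octane-2,6-dione | COc1cc([C@H]2OC(=O)[C@H]3[C@@H]2C(=O)O[C@@H]3c2cc(Br)c(O)c(OC)c2)cc(Br)c1O | intermediate
12 | (1S,4S,5S,8S)-4,8-bis[4-(benzyloxy)-3-bromo-5-methoxyphenyl]-3,7-dioxabicyclo[3.3.0]octane-2,6-dione | COc1cc([C@H]2OC(=O)[C@H]3[C@@H]2C(=O)O[C@@H]3c2cc(Br)c(OCc4ccccc4)c(OC)c2)cc(Br)c1OCc1ccccc1 | intermediate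
13 | (1S,2R,3R,4S)-1,4-bis[4-(benzyloxy)-3-bromo-5-methoxyphenyl]-2,3-bis(hydroxymethyl)butane-1,4-diol | COc1cc([C@@H](O)[C@@H](CO)[C@H](CO)[C@H](O)c2cc(Br)c(OCc3ccccc3)c(OC)c2)cc(Br)c1OCc1ccccc1 | intermediate
14 | tetrakis(TBS) ether of 13 | COc1cc([C@@H](O[Si](C)(C)C(C)(C)C)[C@@H](CO[Si](C)(C)C(C)(C)C)[C@H](CO[Si](C)(C)C(C)(C)C)[C@H](O[Si](C)(C)C(C)(C)C)c2cc(Br)c(OCc3ccccc3)c(OC)c2)cc(Br)c1OCc1ccccc1 | intermediate
15 | 7,7'-bis(TBS) ether 9,9'-diol | COc1cc([C@@H](O[Si](C)(C)C(C)(C)C)[C@@H](CO)[C@H](CO)[C@H](O[Si](C)(C)C(C)(C)C)c2cc(Br)c(OCc3ccccc3)c(OC)c2)cc(Br)c1OCc1ccccc1 | intermediate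
16 | 9-O-monotosylate of 15 (not isolated) | COc1cc([C@@H](O[Si](C)(C)C(C)(C)C)[C@@H](COS(=O)(=O)c4ccc(C)cc4)[C@H](CO)[C@H](O[Si](C)(C)C(C)(C)C)c2cc(Br)c(OCc3ccccc3)c(OC)c2)cc(Br)c1OCc1ccccc1 | intermediate
17 | (3R,4R)-oxolane, 7,7'-bis(TBS) ether, aryl = 4-benzyloxy-3-bromo-5-methoxyphenyl | COc1cc([C@@H](O[Si](C)(C)C(C)(C)C)[C@H]2COC[C@@H]2[C@H](O[Si](C)(C)C(C)(C)C)c2cc(Br)c(OCc3ccccc3)c(OC)c2)cc(Br)c1OCc1ccccc1 | intermediate
18 | (3R,4R)-3,4-bis{(S)-[4-(benzyloxy)-3-bromo-5-methoxyphenyl](hydroxy)methyl}oxolane | COc1cc([C@@H](O)[C@H]2COC[C@@H]2[C@H](O)c2cc(Br)c(OCc3ccccc3)c(OC)c2)cc(Br)c1OCc1ccccc1 | intermediate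
19 | (3R,4R)-3,4-bis[(S)-hydroxy(4-hydroxy-3-methoxyphenyl)methyl]oxolane | COc1cc([C@@H](O)[C@H]2COC[C@@H]2[C@H](O)c2ccc(O)c(OC)c2)ccc1O | target

Total step count: 12. Longest linear sequence: 12 steps (1 → 19).

Steps most likely to fail

1. Step 5 (proposed new method).
- Facial selection may be weak, because a radical–radical combination has an early, almost barrierless transition state.
- The bis(quinone methide) may also be lost before the amide oxygens close. It can tautomerise to the open 8–8' bis(cinnamamide), or an aryl ring can attack to give an aryldihydronaphthalene.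
- Part of the radical pool may couple β–O–4.
- The fallback uses known chemistry, sets out from 3 and returns at 12. The free acid 3 is dimerised with FeCl3 under O2 in aqueous acetone. This is the established conversion of hydroxycinnamic acids into dilactones, in which the carboxyl groups trap the quinone methides. It should give the racemic exo,exo-dibromodilactone F1.
- Mitsunobu benzylation as in step 6 then gives the racemic bis(benzyl ether) F2. F2 is resolved by preparative chromatography on a chiral stationary phase (amylose or cellulose carbamate type), and its (1S,4S,5S,8S) enantiomer is 12.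

2. Step 6.
- The transient phenoxide may expel the benzylic carboxylate. This opens a lactone through a quinone methide, which then tautomerises or is esterified, with loss of the ring and of the C7 configuration.
- The fallback reverses the order of protection and reduction, sets out from 11 and returns at 13. Compound 11 is reduced directly with excess LiAlH4 (THF, −20 → 0 °C) to the phenolic dibromo tetraol F3, in which C7 carries only a poor leaving group.
- Williamson alkylation with BnBr and K2CO3 in acetone then benzylates the two phenols chemoselectively to give 13.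

3. Step 12.
- Hydrogenolysis may run on to the benzylic C7–OH bonds once the para phenols are free.
- Insufficient buffering of HBr may cause ionisation and epimerisation at C7.
- The fallback masks the sensitive bonds during the reduction, sets out from 17 and returns at 19. Compound 17 is hydrogenolysed under the same Pd/C, H2, NaOAc conditions while C7–O and C7'–O are still shielded as bulky silyl ethers. This should give the debrominated, debenzylated bis(silyl ether) F4.
- F4 is then desilylated with TBAF/AcOH in THF to 19.

Further compounds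
F1 | step 5 | racemic exo,exo-4,8-bis(3-bromo-4-hydroxy-5-methoxyphenyl)-3,7-dioxabicyclo[3.3.0]octane-2,6-dione (both enantiomers) | COc1cc([C@H]2OC(=O)[C@H]3[C@@H]2C(=O)O[C@@H]3c2cc(Br)c(O)c(OC)c2)cc(Br)c1O.COc1cc([C@@H]2OC(=O)[C@@H]3[C@H]2C(=O)O[C@H]3c2cc(Br)c(O)c(OC)c2)cc(Br)c1O
F2 | step 5 | racemic exo,exo-4,8-bis[4-(benzyloxy)-3-bromo-5-methoxyphenyl]-3,7-dioxabicyclo[3.3.0]octane-2,6-dione (both enantiomers) | COc1cc([C@H]2OC(=O)[C@H]3[C@@H]2C(=O)O[C@@H]3c2cc(Br)c(OCc4ccccc4)c(OC)c2)cc(Br)c1OCc1ccccc1.COc1cc([C@@H]2OC(=O)[C@@H]3[C@H]2C(=O)O[C@H]3c2cc(Br)c(OCc4ccccc4)c(OC)c2)cc(Br)c1OCc1ccccc1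
F3 | step 6 | (1S,2R,3R,4S)-1,4-bis(3-bromo-4-hydroxy-5-methoxyphenyl)-2,3-bis(hydroxymethyl)butane-1,4-diol | COc1cc([C@@H](O)[C@@H](CO)[C@H](CO)[C@H](O)c2cc(Br)c(O)c(OC)c2)cc(Br)c1O
F4 | step 12 | (3R,4R)-3,4-bis[(S)-(tert-butyldimethylsilyloxy)(4-hydroxy-3-methoxyphenyl)methyl]oxolane | COc1cc([C@@H](O[Si](C)(C)C(C)(C)C)[C@H]2COC[C@@H]2[C@H](O[Si](C)(C)C(C)(C)C)c2ccc(O)c(OC)c2)ccc1O
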